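Everything rests on unzipping ring C at C4a–C4, C4–C3 and O1–C2. The feature exploited is that the C4 carbonyl carbon has only two carbon neighbours, C4a of ring A and C3, while O1 sits on the adjacent C8a. An ortho-iodophenol, carbon monoxide and the ring B/D arylacetylene therefore supply all ring C atoms. A single palladium-catalysed carbonylative alkynylation with amine-relayed 6-endo closure gives the achiral flavone bearing the complete carbon skeleton. Its precursors are 2-iodo-5-(triisopropylsilyloxy)phenol and 6-ethynyl-2,2-dimethyl-8-prenyl-2H-chromene. C2 is set afterwards as R by ligand-controlled copper hydride 1,4-reduction under aprotic conditions, and buffered fluoride then frees the C7 phenol.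

Key step: step 6

Numbering: flavanone numbering is used (O1, C2, C3, C4, C4a, C5–C8, C8a). Ring A is the resorcinol-derived benzene, ring C the pyranone, ring B the 2-aryl ring, and ring D the dimethylpyran fused to ring B.

Assumption: the sense of induction in step 7 cannot be predicted with certainty for a flavone. (R)-DTBM-SEGPHOS is written by analogy with cyclic β,β-disubstituted enones, and its commercial antipode is used instead if a pilot run shows hydride delivery to the Re face of C2.

Step 1
Reactants: 1 4-hydroxybenzaldehyde; 2 prenyl bromide (1-bromo-3-methylbut-2-ene)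
Product: 3 4-hydroxy-3-(3-methylbut-2-en-1-yl)benzaldehyde
Conditions: KOH (10% aq), 2 (1.0 equiv), rt
Reagents that add atoms: prenyl bromide 2, CC(C)=CCBr
Why: Ortho C-alkylation of an ambident phenoxide, in which water hydrogen-bonds the oxygen so that the ring carbon ortho to it (para is blocked by CHO) attacks the primary carbon of 2 in an SN2 sense and rearomatises to the linear prenyl phenol, a known if only modestly efficient reaction of this very phenol that is acceptable on commodity materials.

Step 2
Reactants: 3 4-hydroxy-3-(3-methylbut-2-en-1-yl)benzaldehyde; 4 3-chloro-3-methylbut-1-yne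
Product: 5 3-(3-methylbut-2-en-1-yl)-4-[(2-methylbut-3-yn-2-yl)oxy]benzaldehyde
Conditions: 4 (1.4 equiv), DBU, CuCl2·2H2O (1 mol %), MeCN, 0 °C, N2
Reagents that add atoms: 3-chloro-3-methylbut-1-yne 4, C#CC(C)(C)Cl
Why: Copper-catalysed propargylic etherification, in which the copper acetylide of 4 ionises to an allenylidene-type electrophile that the DBU phenoxide captures at the tertiary carbon, a mode that suits acidic, electron-poor phenols and leaves the aldehyde and the prenyl group untouched.

Step 3
Reactants: 5 3-(3-methylbut-2-en-1-yl)-4-[(2-methylbut-3-yn-2-yl)oxy]benzaldehyde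
Product: 8 2,2-dimethyl-8-(3-methylbut-2-en-1-yl)-2H-chromene-6-carbaldehyde, via allenylphenol 6 (not isolated), via ortho-quinone methide 7 (not isolated)
Conditions: PhNEt2, 185 °C, Ar
Reagents that add atoms: none
Why: Aromatic propargyl Claisen rearrangement to the only free ortho carbon and tautomerisation give 6, a 1,5-hydrogen shift gives 7 and oxa-6π electrocyclisation closes ring D, the standard thermal cascade of aryl 1,1-dimethylpropargyl ethers, which uses no reagent that could harm the prenyl or formyl group.

Step 4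
Reactants: 8 2,2-dimethyl-8-(3-methylbut-2-en-1-yl)-2H-chromene-6-carbaldehyde
Product: 9 6-ethynyl-2,2-dimethyl-8-(3-methylbut-2-en-1-yl)-2H-chromene
Conditions: dimethyl (1-diazo-2-oxopropyl)phosphonate, K2CO3, MeOH, 0 °C to rt
Reagents that add atoms: dimethyl (1-diazo-2-oxopropyl)phosphonate, COP(=O)(OC)C(=[N+]=[N-])C(C)=O
Why: Ohira–Bestmann variant of the Seyferth–Gilbert homologation, in which methanolysis frees the diazomethylphosphonate anion, this olefinates the non-enolisable aldehyde, and loss of N2 with a 1,2-hydrogen shift gives the terminal alkyne under conditions too mild to touch either alkene.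

Step 5
Reactants: 10 4-iodoresorcinol
Product: 11 2-iodo-5-(triisopropylsilyloxy)phenol
Conditions: TIPSCl (1.0 equiv, slow addition), imidazole, CH2Cl2–DMF, −10 to 0 °C
Reagents that add atoms: triisopropylsilyl chloride, CC(C)[Si](Cl)(C(C)C)C(C)C
Why: Imidazole-promoted silylation with one equivalent of a bulky chlorosilane should take the open hydroxyl para to iodine, because the other hydroxyl is shielded by the large ortho iodine atom, and any regioisomer or bis-ether is removed by chromatography.

Step 6
Reactants: 11 2-iodo-5-(triisopropylsilyloxy)phenol; 12 carbon monoxide; 9 6-ethynyl-2,2-dimethyl-8-(3-methylbut-2-en-1-yl)-2H-chromene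
Product: 15 2-[2,2-dimethyl-8-(3-methylbut-2-en-1-yl)-2H-chromen-6-yl]-7-(triisopropylsilyloxy)-4H-chromen-4-one, via ynone 13 (not isolated), via enaminone 14 (not isolated)
Conditions: PdCl2(PPh3)2 (5 mol %), CO (10 bar), Et2NH, 90 °C, no copper salt
Reagents that add atoms: carbon monoxide 12, [C-]#[O+]
Why: Zerovalent palladium formed from PdCl2(PPh3)2 inserts into the C4a–I bond of 11, migratory insertion of CO gives the aroylpalladium iodide, and the amine-deprotonated terminus of 9 (the future C3) is acylated to release ynone 13. This is the known carbonylative Sonogashira coupling of 2-iodophenols with arylacetylenes followed by amine-mediated flavone annulation. Et2NH adds to C2 of 13 to give enaminone 14, whose phenol O1 attacks C2 and expels the amine, a 6-endo-trig addition–elimination that closes ring C as the aromatic 4-pyranone. No stereocentre is created. The step needs CO uptake ahead of direct alkynylation, secured by CO pressure, by the electron-rich aryl group that migrates readily and by the absence of copper salts, and it needs 6-endo over 5-exo closure, secured because only C2 of 14 is electrophilic. The terminal alkyne outcompetes the trisubstituted prenyl and the 1,2-disubstituted ring D alkene for the acylpalladium species, and the hindered TIPS ether should resist the anhydrous amine.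

Step 7
Reactants: 15 2-[2,2-dimethyl-8-(3-methylbut-2-en-1-yl)-2H-chromen-6-yl]-7-(triisopropylsilyloxy)-4H-chromen-4-one
Product: 17 (R)-2-[2,2-dimethyl-8-(3-methylbut-2-en-1-yl)-2H-chromen-6-yl]-7-(triisopropylsilyloxy)chroman-4-one, via silyl enol ether 16 (not isolated)
Conditions: Cu(OAc)2·H2O (5 mol %), (R)-DTBM-SEGPHOS (5.5 mol %), (EtO)2MeSiH (1.5 equiv), toluene, 0 °C to rt, no alcohol additive; then AcOH–THF–H2O, 0 °C (no fluoride while silane is present)
Reagents that add atoms: none
Why: Proposed new method: the ligated monovalent copper hydride formed from Cu(OAc)2 and the silane should deliver hydride to C2, the β-carbon of the C2=C3–C4=O vinylogous ester, on the Si face left open by the C2-symmetric bisphosphine, which sets C2 as R, and σ-bond metathesis of the copper enolate with (EtO)2MeSiH gives 16 and regenerates the hydride. Omitting a protic additive keeps the product masked as 16, which can neither expel O1 (no ring opening, no racemisation) nor be reduced at C4, and mild acidic hydrolysis then protonates C3, which is not stereogenic. The prenyl alkene is unpolarised and inert. Hydrocupration of the electron-rich, 1,2-disubstituted ring D styrene next to a quaternary carbon should be far slower than hydride transfer to the carbonyl-activated alkene at or below room temperature and has no proton source for turnover. The closest known reaction type is the asymmetric copper hydride 1,4-reduction of β,β-disubstituted cyclic enones and of 2-alkylchromones, whereas a 2-arylchromone is a more hindered and more conjugated acceptor that is not secured as a substrate.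

Step 8
Reactants: 17 (R)-2-[2,2-dimethyl-8-(3-methylbut-2-en-1-yl)-2H-chromen-6-yl]-7-(triisopropylsilyloxy)chroman-4-one
Product: 18 ent-abyssinone III
Conditions: TBAF (1.1 equiv), AcOH (1.5 equiv), THF, 0 °C
Reagents that add atoms: none
Why: Fluoride-mediated cleavage of the aryl silyl ether with acetic acid present protonates the C7 phenoxide at once, so the medium never becomes basic enough to enolise C3 or open ring C by retro-oxa-Michael reaction, and C2 stays R while both alkenes are unaffected.

Compound list
1 | 4-hydroxybenzaldehyde | O=Cc1ccc(O)cc1 | starting material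
2 | prenyl bromide (1-bromo-3-methylbut-2-ene) | CC(C)=CCBr | starting material
3 | 4-hydroxy-3-(3-methylbut-2-en-1-yl)benzaldehyde | CC(C)=CCc1cc(C=O)ccc1O | intermediate
4 | 3-chloro-3-methylbut-1-yne | C#CC(C)(C)Cl | starting material
5 | 3-(3-methylbut-2-en-1-yl)-4-[(2-methylbut-3-yn-2-yl)oxy]benzaldehyde | CC(C)=CCc1cc(C=O)ccc1OC(C)(C)C#C | intermediate
6 | 4-hydroxy-3-(3-methylbuta-1,2-dien-1-yl)-5-(3-methylbut-2-en-1-yl)benzaldehyde (allenylphenol, not isolated) | CC(C)=CCc1cc(C=O)cc(C=C=C(C)C)c1O | intermediate
7 | 3-(3-methylbut-2-en-1-ylidene)-5-(3-methylbut-2-en-1-yl)-4-oxocyclohexa-1,5-diene-1-carbaldehyde (ortho-quinone methide, exocyclic geometry undefined, not isolated) | CC(C)=CCC1=CC(C=O)=CC(=CC=C(C)C)C1=O | intermediate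
8 | 2,2-dimethyl-8-(3-methylbut-2-en-1-yl)-2H-chromene-6-carbaldehyde | CC(C)=CCc1cc(C=O)cc2c1OC(C)(C)C=C2 | intermediate
9 | 6-ethynyl-2,2-dimethyl-8-(3-methylbut-2-en-1-yl)-2H-chromene | CC(C)=CCc1cc(C#C)cc2c1OC(C)(C)C=C2 | intermediate
10 | 4-iodoresorcinol (4-iodobenzene-1,3-diol) | Oc1ccc(I)c(O)c1 | starting material
11 | 2-iodo-5-(triisopropylsilyloxy)phenol | Oc1cc(O[Si](C(C)C)(C(C)C)C(C)C)ccc1I | intermediate
12 | carbon monoxide | [C-]#[O+] | starting material
13 | 1-[2-hydroxy-4-(triisopropylsilyloxy)phenyl]-3-[2,2-dimethyl-8-(3-methylbut-2-en-1-yl)-2H-chromen-6-yl]prop-2-yn-1-one (ynone, not isolated) | CC(C)=CCc1cc(C#CC(=O)c2ccc(O[Si](C(C)C)(C(C)C)C(C)C)cc2O)cc2c1OC(C)(C)C=C2 | intermediate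
14 | 3-(diethylamino)-1-[2-hydroxy-4-(triisopropylsilyloxy)phenyl]-3-[2,2-dimethyl-8-(3-methylbut-2-en-1-yl)-2H-chromen-6-yl]prop-2-en-1-one (enaminone, alkene geometry undefined, not isolated) | CCN(CC)C(=CC(=O)c1ccc(O[Si](C(C)C)(C(C)C)C(C)C)cc1O)c1cc(CC=C(C)C)c2OC(C)(C)C=Cc2c1 | intermediate
15 | 2-[2,2-dimethyl-8-(3-methylbut-2-en-1-yl)-2H-chromen-6-yl]-7-(triisopropylsilyloxy)-4H-chromen-4-one (flavone) | CC(C)=CCc1cc(-c2cc(=O)c3ccc(O[Si](C(C)C)(C(C)C)C(C)C)cc3o2)cc2c1OC(C)(C)C=C2 | intermediate
16 | (R)-4-[diethoxy(methyl)silyloxy]-2-[2,2-dimethyl-8-(3-methylbut-2-en-1-yl)-2H-chromen-6-yl]-7-(triisopropylsilyloxy)-2H-chromene (silyl enol ether, not isolated) | CC(C)=CCc1cc([C@H]2C=C(O[Si](C)(OCC)OCC)c3ccc(O[Si](C(C)C)(C(C)C)C(C)C)cc3O2)cc2c1OC(C)(C)C=C2 | intermediate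
17 | (R)-2-[2,2-dimethyl-8-(3-methylbut-2-en-1-yl)-2H-chromen-6-yl]-7-(triisopropylsilyloxy)chroman-4-one | CC(C)=CCc1cc([C@H]2CC(=O)c3ccc(O[Si](C(C)C)(C(C)C)C(C)C)cc3O2)cc2c1OC(C)(C)C=C2 | intermediate
18 | ent-abyssinone III, (R)-7-hydroxy-2-[2,2-dimethyl-8-(3-methylbut-2-en-1-yl)-2H-chromen-6-yl]chroman-4-one | CC(C)=CCc1cc([C@H]2CC(=O)c3ccc(O)cc3O2)cc2c1OC(C)(C)C=C2 | target

Total step count: 8. Longest linear sequence: 7 (steps 1, 2, 3, 4, 6, 7, 8).

Steps most likely to fail

First, step 7. The risks are sluggish hydride transfer to the vinylogous ester, poor facial selectivity, ring opening of the copper enolate before it is silylated, and stray reaction at the ring D alkene.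
- The fallback uses known chemistry only. It sets out from aldehyde 8 and comes back at 17.
- Claisen–Schmidt condensation of 8 with commercial 2',4'-dihydroxyacetophenone (CC(=O)c1ccc(O)cc1O; KOH, EtOH–H2O, rt) should give (E)-1-(2,4-dihydroxyphenyl)-3-(ring B/D aryl)prop-2-en-1-one F1.
- NaOAc in refluxing EtOH closes it by oxa-Michael addition to racemic abyssinone III F2.
- TIPSCl and imidazole give the racemic 7-O-TIPS flavanone F3.
- Kinetic resolution follows by asymmetric transfer hydrogenation (RuCl(p-cymene)[(S,S)-TsDPEN], HCO2H–Et3N, EtOAc, rt, stopped near half conversion). It should reduce the 2S ketone to the cis-(2S,4S)-flavan-4-ol F4 and leave 17, which is separated by chromatography.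
- The isolated alkenes are inert to this catalyst.

Second, step 6. The risks are direct alkynylation without CO uptake, aminocarbonylation of the acylpalladium species by the amine, 5-exo closure, and loss of the silyl group in hot amine.
- The fallback brings C4 in as an aldehyde carbon instead of CO. It sets out from alkyne 9 and comes back at ynone 13.
- Commercial 2,4-dihydroxybenzaldehyde (O=Cc1ccc(O)cc1O) is silylated at the non-chelated 4-hydroxyl (TIPSCl, imidazole, CH2Cl2) to 2-hydroxy-4-(triisopropylsilyloxy)benzaldehyde F5.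
- F5 is pre-deprotonated with NaH, and 9, deprotonated with n-BuLi in THF at −78 °C, is added to give the racemic propargylic alcohol F6.
- MnO2 in CH2Cl2 oxidises this to 13.
- Treatment of 13 with Et2NH in DMF at rt to 40 °C then leads through 14 to 15.

Third, step 1. O-alkylation and double alkylation compete with ortho C-alkylation of the ambident phenoxide.
- The fallback installs the prenyl group last by cross-coupling. It sets out from chloride 4 and comes back at aldehyde 8.
- Commercial 3-bromo-4-hydroxybenzaldehyde (O=Cc1ccc(O)c(Br)c1) is etherified with 4 under the conditions of step 2 to 3-bromo-4-[(2-methylbut-3-yn-2-yl)oxy]benzaldehyde F7.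
- Heating as in step 3 gives 8-bromo-2,2-dimethyl-2H-chromene-6-carbaldehyde F8.
- Stille coupling with tributyl(3-methylbut-2-en-1-yl)stannane (CCCC[Sn](CCCC)(CCCC)CC=C(C)C; Pd(PPh3)4, DMF, 100 °C) should give 8 with the linear prenyl group.

Further compounds
F1 | step 7 | (E)-1-(2,4-dihydroxyphenyl)-3-[2,2-dimethyl-8-(3-methylbut-2-en-1-yl)-2H-chromen-6-yl]prop-2-en-1-one | CC(C)=CCc1cc(/C=C/C(=O)c2ccc(O)cc2O)cc2c1OC(C)(C)C=C2
F2 | step 7 | racemic abyssinone III | CC(C)=CCc1cc(C2CC(=O)c3ccc(O)cc3O2)cc2c1OC(C)(C)C=C2
F3 | step 7 | racemic 2-[2,2-dimethyl-8-(3-methylbut-2-en-1-yl)-2H-chromen-6-yl]-7-(triisopropylsilyloxy)chroman-4-one | CC(C)=CCc1cc(C2CC(=O)c3ccc(O[Si](C(C)C)(C(C)C)C(C)C)cc3O2)cc2c1OC(C)(C)C=C2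
F4 | step 7 | (2S,4S)-2-[2,2-dimethyl-8-(3-methylbut-2-en-1-yl)-2H-chromen-6-yl]-7-(triisopropylsilyloxy)chroman-4-ol | CC(C)=CCc1cc([C@@H]2C[C@H](O)c3ccc(O[Si](C(C)C)(C(C)C)C(C)C)cc3O2)cc2c1OC(C)(C)C=C2
F5 | step 6 | 2-hydroxy-4-(triisopropylsilyloxy)benzaldehyde | O=Cc1ccc(O[Si](C(C)C)(C(C)C)C(C)C)cc1O
F6 | step 6 | racemic 1-[2-hydroxy-4-(triisopropylsilyloxy)phenyl]-3-[2,2-dimethyl-8-(3-methylbut-2-en-1-yl)-2H-chromen-6-yl]prop-2-yn-1-ol | CC(C)=CCc1cc(C#CC(O)c2ccc(O[Si](C(C)C)(C(C)C)C(C)C)cc2O)cc2c1OC(C)(C)C=C2
F7 | step 1 | 3-bromo-4-[(2-methylbut-3-yn-2-yl)oxy]benzaldehyde | O=Cc1ccc(OC(C)(C)C#C)c(Br)c1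
F8 | step 1 | 8-bromo-2,2-dimethyl-2H-chromene-6-carbaldehyde | O=Cc1cc(Br)c2OC(C)(C)C=Cc2c1
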